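## The problem

The target 20 is a germacranolide: a ten-membered carbocycle (C1–C10) fused through C6 and C7 to a butenolide (C7=C11, carbonyl C12, ring oxygen on C6) whose C11 carries an acetoxymethyl group (C13). The carbocycle holds a trans-1,10-epoxide with the C14 methyl on C10, an acetoxy group at C3 and an E-trisubstituted alkene C4=C5 bearing the C15 methyl. Ten-membered rings close poorly from open chains, so the ring is better obtained by expanding a bicycle than by cyclisation. Of the four stereocentres (1R,3S,6R,10R), C6 is the natural anchor. It fixes the sense of the crown conformation of an E,E-cyclodeca-1(10),4-diene, and that conformation can direct a hydride to one face of a C3 ketone and a peracid to the outer face of C1=C10. The E geometry of C1=C10 guarantees the trans relation of C1 and C10. The molecule is fragile: the 1(10),4-diene and above all the 1,10-epoxide facing C4=C5 cyclise transannularly with acid, the diene undergoes Cope rearrangement on heating, and the allylic acetates ionise easily. H6 of the butenolide (γ to the lactone carbonyl and allylic to C4=C5) is acidic, so base would erase the one stereocentre that is bought in. The enabling feature is that a bond drawn from C5 to C10 turns the skeleton into the eudesmane of α-santonin 1, which has all fifteen carbons, oxygen at C3, C6 and C12 and the correct C6 configuration. Conversely, in a eudesma-1,3-diene (C1=C2–C3=C4) the C5–C10 bond is the σ bond of a cyclohexa-1,3-diene and can be cut by light to leave exactly C1=C10 and C4=C5. Santonin lacks oxygen on C13 and unsaturation between C7 and C11, and when these are added relative to the ring expansion is the main design question.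

## Retrosynthesis

Target 20 is cut first at the two C–O bonds of the oxirane, giving triene 18 (3β,13-diacetoxygermacra-1(10),4,7(11)-trien-12,6α-olide) and peracid 19. Of the three alkenes of 18 only C1=C10 is electron-rich: C4=C5 is flanked by two allylic oxygens and C7=C11 is conjugated to the carbonyl. Making this cut last keeps the acid-labile epoxide out of every other step, whereas carrying it from earlier would expose it to the dehydrating agent of the next cut. The forward reaction must choose the outer face of C1=C10.

In 18 the C7=C11 bond is cut by adding water across it with the hydroxyl on C11, giving tertiary alcohol 17. Its two acetyl C–O bonds lead to triol 16 and acetic anhydride 9. A late dehydration means the butenolide with its acidic H6 never meets base or a C3 ketone, and C13 is already oxygenated when the alkene appears. The neighbouring option, forming the butenolide first and oxidising its methyl group afterwards, has no selective reagent beside two trisubstituted alkenes. The precursor has a robust α-hydroxy lactone in place of the butenolide. The forward steps must acylate two of three hydroxyls and eliminate toward C7, not C13.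

Triol 16 is traced to trienyl acetate 13 (3,11β,13-triacetoxygermacra-1(10),2,4-trien-12,6α-olide) by removing the C3–H bond and the C2 proton, by way of 3-ketone 14 unmasked from the enol acetate. The ketone is made and reduced in one flask, because the isolated β,γ-unsaturated ketone would slip into conjugation with base. This takes the problem back to a compound with no stereocentre on the ten-membered ring other than C6 and C7. The forward step must deliver hydride to the α-face of C3.

The central disconnection reconnects C5 to C10 in 13: the 1(10),2,4-triene becomes the cyclohexa-1,3-diene of the trans-fused eudesmane 12 (3,11β,13-triacetoxy-5αH-eudesma-1,3-dien-12,6α-olide). Against closures at C1–C10, C2–C3 or C4–C5, this cut needs no new stereocentre, no high dilution and no separate control of alkene geometry, since both E alkenes follow from conrotatory opening of a trans-fused ring. It simplifies a ten-membered triene to a decalin with every carbon in place. The forward reaction must be run cold and stopped in time, because the opening is photoreversible and the triene recloses thermally.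

Diene 12 is the enol acetate of enone 8 (11β,13-dihydroxy-3-oxo-5αH-eudesm-1-en-12,6α-olide), acetylated on both hydroxyls. The cut is at three acetyl C–O bonds: acetic anhydride 9 for O13 by way of monoacetate 11, and isopropenyl acetate 10 for the enol and tertiary oxygens. The C11–O and C13–O bonds of 8 are then cut back to the exocyclic alkene of dienone 6 (3-oxo-5αH-eudesma-1,11(13)-dien-12,6α-olide), with NMO 7 as oxidant. Oxidising C13 here, where the only other alkene is a hindered enone, is what allows the late dehydration; after ring expansion the same oxidation would compete with two electron-rich alkenes. The forward reaction must leave C1=C2 alone.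

Both π bonds of 6 (C1=C2 and C11=C13) are removed together by retro selenoxide elimination through bis-selenide 5, made with PhSeCl 4. This leads to the saturated keto lactone 3 (tetrahydrosantonin with equatorial 4α-methyl), which comes from α-santonin 1 by addition of two molecules of hydrogen. Saturating ring A and then restoring C1=C2 looks roundabout, but the C1=C2/C4=C5 dienone of santonin cannot be enolised into a diene that opens across C5–C10. Only a trans-fused 1-en-3-one gives the C1=C2–C3=C4 diene. The forward steps must hydrogenate C4=C5 from the α-face and deprotonate the ketone at C2 rather than C4.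

## Roads not taken

Alternative 1: sulfonium ylide epoxidation that closes the ring. The cut is at C1–C10 and C1–O together. In the open-chain sulfonium salt A2, C1 is the CH2 of a diphenylsulfonium group and C10 is a methyl ketone. Deprotonation next to sulfur gives an ylide that adds to the ketone (C1–C10), and the alkoxide then displaces the sulfide (C1–O, Corey–Chaykovsky reaction) to give bis-silyl ether A1. Desilylation and acetylation would finish the target.
- Merits: ring and epoxide are made in one operation, no chemoselective epoxidation of a triene is needed, C3 is set in an open chain by reliable asymmetric methods, and the route is convergent.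
- Weak points: closing a ten-membered ring through a reversible betaine must compete with intermolecular reaction. Nothing in A2 controls which face of the methyl ketone is attacked or the relative configuration of C1 and C10. The base that forms the ylide also meets H6 of the butenolide, whose removal would racemise C6. A2 itself (two stereocentres, an E-trisubstituted alkene, the butenolide) needs a long synthesis.
- Comparison: A1 is better exactly where the chosen route is weakest, the facial selectivity of the last epoxidation and the configuration at C3, which it settles before or during ring formation. The chosen route sets against this that C6 and both alkene geometries are guaranteed by santonin and by orbital symmetry, that the ring forms without dilution, and that nine steps suffice.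

Alternative 2: anionic oxy-Cope ring expansion. The cut is again C5–C10, with C2–C3 formed in exchange. The potassium alkoxide of cyclohexanol A4 (vinyl on C10 and alkenyl on C5, trans) rearranges through a chair transition state, the six-membered ring opens to the ten-membered ring, and the C10 enolate is trapped as enol triflate A3.
- Merits: the rearrangement is thermal and made irreversible by enolate formation, so no photostationary state limits conversion. The chair transition state transmits the ring configuration into both E alkenes and, through the enol ether geometry, into C3. The triflate is a handle for the C14 methyl.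
- Weak points: A3 still lacks C11–C13, the lactone, the C14 methyl and the epoxide. A methyl cross-coupling, deketalisation, butenolide annulation at C6/C7 and three protecting-group removals must follow. A4 has three stereocentres and a stereodefined enol ether to be made enantioselectively.
- Comparison: as a ring-forming event the oxy-Cope is the more reliable of the two (irreversible, no light, easier to scale), and it fixes C3 before the ring exists. The chosen route answers with a starting material that already holds all carbons, the lactone and C6, so no skeletal bond has to be made.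

Alternative 3: ring-closing alkyne metathesis. The cut is at C4–C5. Diyne A6, with methyl-capped alkynes at C4 and C5, would be closed by Mo(≡CAr)(OSiPh3)3 (Ar = 4-methoxyphenyl) to cycloalkyne A5. Trans-hydrostannation and methylation of the alkenylstannane would give the E-trisubstituted C4=C5 bond, followed by desilylation and acetylation.
- Merits: alkyne metathesis tolerates the epoxide, silyl ethers and butenolide. The epoxide is made early on an open chain under reagent control. The E geometry of C4=C5 comes from the trans-addition and does not depend on ring conformation.
- Weak points: a ten-membered cycloalkyne that also contains a trans-epoxide and an sp2 ring-fusion carbon is strained, and closure to rings of this size tends to give way to oligomerisation. The propargylic C6–O bond and H6 are sensitive. Regiocontrol in the hydrostannation needs a free propargylic hydroxyl, which costs protecting-group steps.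
- Comparison: A5 would give firmer control of C4=C5 in the presence of the finished epoxide, and a more modular route. The chosen plan obtains the same geometry from conrotation and needs neither a strained alkyne nor three further steps at C4/C5.

Key step: step 5

Assumption: the configurations drawn at C4 of 3–11 and at C11 of 5–17 (both erased later) follow the usual behaviour of the trans-fused santonin lactone, namely an equatorial 4α-methyl after equilibration and reagent approach to C11 from the β-face, anti to H7; neither affects a stereocentre of the target.

Step 1
Reactants: 1 α-santonin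
Product: 3 3-oxo-4βH,5αH,11βH-eudesman-12,6α-olide (tetrahydrosantonin with equatorial 4α-methyl), via axial 4β-methyl epimer 2 (not isolated)
Conditions: H2 (1 atm), 10% Pd/C, EtOAc, rt; filter; then HCl (cat.), EtOH, rt
Reagents that add atoms: none
Why: Heterogeneous hydrogenation of the cross-conjugated dienone; hydrogen should reach C5 from the α-face opposite the angular C10 methyl and give the trans-fused decalone, and acid equilibration through the enol places the C4 methyl equatorial. The lactone and C6, C7 and C11 are not touched.

Step 2
Reactants: 3 tetrahydrosantonin (4α-methyl); 4 phenylselenenyl chloride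
Product: 6 3-oxo-4βH,5αH-eudesma-1,11(13)-dien-12,6α-olide, via bis(phenylseleno) ketolactone 5 (not isolated)
Conditions: LiN(iPr)2 (2.3 equiv), THF, −78 °C; PhSeCl (2.4 equiv), −78 °C; then 30% H2O2, pyridine, CH2Cl2, 0 °C → rt
Reagents that add atoms: phenylselenenyl chloride, Cl[Se]c1ccccc1 (the phenylseleno groups of 5; none of its atoms remain in 6)
Why: Kinetic double deprotonation (ketone C2–H, then lactone C11–H), enolate selenenylation and selenoxide syn-elimination. The C2 selenoxide can only eliminate toward C1; the C11 selenoxide, introduced on the β-face anti to H7, can only eliminate into the methyl group, so the 1-en-3-one and the exocyclic α-methylene lactone should form together.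

Step 3
Reactants: 6 3-oxo-4βH,5αH-eudesma-1,11(13)-dien-12,6α-olide; 7 N-methylmorpholine N-oxide
Product: 8 11β,13-dihydroxy-3-oxo-4βH,5αH-eudesm-1-en-12,6α-olide
Conditions: OsO4 (2 mol %), NMO (1.2 equiv), acetone–H2O, 0 °C → rt
Reagents that add atoms: N-methylmorpholine N-oxide, C[N+]1([O-])CCOCC1; water, O
Why: Catalytic osmium tetroxide dihydroxylation with NMO as reoxidant; the unhindered 1,1-disubstituted acrylate-type alkene should react before the enone C1=C2, which is more electron-poor and neopentylic. Osmylation from the β-face, anti to H7, sets C11 as 11β-OH, a centre that is erased in step 8.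

Step 4
Reactants: 8 11β,13-dihydroxy-3-oxo-4βH,5αH-eudesm-1-en-12,6α-olide; 9 acetic anhydride; 10 isopropenyl acetate
Product: 12 3,11β,13-triacetoxy-5αH-eudesma-1,3-dien-12,6α-olide, via 13-monoacetate 11 (not isolated)
Conditions: Ac2O, pyridine, 0 °C → rt; evaporate; then isopropenyl acetate (solvent), TsOH·H2O (cat.), 90 °C with slow removal of acetone
Reagents that add atoms: acetic anhydride, CC(=O)OC(C)=O; isopropenyl acetate, CC(=C)OC(C)=O
Why: Ac2O/pyridine esterifies only the primary alcohol, which prevents acetonide formation in the second stage. Acid-catalysed enol acetylation can enolise the 1-en-3-one only toward C4 (C10 is quaternary), giving the homoannular 1,3-dienyl acetate, and the same reagent acetylates the tertiary hydroxyl.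

Step 5
Reactants: 12 3,11β,13-triacetoxy-5αH-eudesma-1,3-dien-12,6α-olide
Product: 13 3,11β,13-triacetoxygermacra-1(10),2,4-trien-12,6α-olide (ring bonds trans at C1=C10, cis at C2=C3, trans at C4=C5)
Conditions: hν (254 nm, low-pressure Hg lamp, quartz), degassed THF–MeOH, −78 °C, to partial conversion; solution kept at −78 °C for step 6
Reagents that add atoms: none
Why: Photochemical six-electron electrocyclic opening of a cyclohexa-1,3-diene to a hexatriene, conrotatory in the excited state (Woodward–Hoffmann rules); the dienyl acetate is the only chromophore expected to absorb at 254 nm. The closest known reaction type is the low-temperature photolysis of trans-fused eudesma-1,3-dien-12,6-olides and their 3-acetoxy derivatives to germacra-1(10),2,4-trienolides. The ten-membered ring is not closed by bond formation: it is unveiled by scission of the C5–C10 bond shared by the two six-membered rings, the only σ bond joining the diene termini. No stereocentre is created; C5 and C10 become trigonal, and C6, C7 and C11 take no part. The selectivity needed is E geometry at both new trisubstituted alkenes: conrotation of a trans-fused diene turns the C5–C6 and C10–C9 bonds both outward (the inward mode is impossible inside the ring), which gives trans C1=C10 and trans C4=C5 flanking the cis C2=C3 enol acetate. Irradiation at −78 °C suppresses thermal disrotatory reclosure to a cis-fused diene, and stopping short of prolonged irradiation limits secondary photoisomerisation. The C3 acetoxy group carries the C3 oxygen into the triene as a masked ketone.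

Step 6
Reactants: 13 3,11β,13-triacetoxygermacra-1(10),2,4-trien-12,6α-olide
Product: 16 3β,11β,13-trihydroxygermacra-1(10)E,4E-dien-12,6α-olide, via dienone 14 (not isolated), via hydroxy diacetate 15 (not isolated)
Conditions: NaBH4, K2CO3, MeOH–THF, −40 → −10 °C; acetone; then K2CO3, MeOH, 0 °C → rt
Reagents that add atoms: none
Why: Deconjugative borohydride reduction of a dienol acetate: methanolysis of the enol ester gives the dienolate, which is protonated kinetically at C2 to the β,γ-unsaturated ketone 14 and reduced at once, before C1=C10 can move into conjugation. In the crown conformer the C3 carbonyl is twisted out of the C4=C5 plane and its β-face is covered by the C4 methyl, so hydride should enter from the α-face and give the equatorial 3β-alcohol (3S). Excess hydride is destroyed cold to protect the α-oxygenated lactone before the two ester acetates are removed by methanolysis; products from unconverted 12 are separated at this stage.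

Step 7
Reactants: 16 3β,11β,13-trihydroxygermacra-1(10)E,4E-dien-12,6α-olide; 9 acetic anhydride
Product: 17 3β,13-diacetoxy-11β-hydroxygermacra-1(10)E,4E-dien-12,6α-olide
Conditions: Ac2O, pyridine, CH2Cl2, 0 °C → rt (no DMAP)
Reagents that add atoms: acetic anhydride, CC(=O)OC(C)=O
Why: Pyridine-mediated acylation distinguishes the primary and the secondary allylic hydroxyl from the hindered tertiary α-hydroxy lactone, which stays free as the future leaving group.

Step 8
Reactants: 17 3β,13-diacetoxy-11β-hydroxygermacra-1(10)E,4E-dien-12,6α-olide
Product: 18 3β,13-diacetoxygermacra-1(10)E,4E,7(11)-trien-12,6α-olide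
Conditions: SOCl2, pyridine, CH2Cl2, −30 → 0 °C
Reagents that add atoms: none
Why: Dehydration of a tertiary alcohol through its chlorosulfite by anti-periplanar E2: the 11β-oxygen and H7α are trans on the lactone ring, the new alkene is tetrasubstituted and conjugated (Zaitsev), and elimination away from the oxygen-bearing C13 is the normal preference. Pyridine buffers the acid-sensitive cyclodecadiene and is too weak a base to touch H6.

Step 9
Reactants: 18 3β,13-diacetoxygermacra-1(10)E,4E,7(11)-trien-12,6α-olide; 19 3-chloroperbenzoic acid
Product: 20 (1R,3S,4E,6R,10R)-3,13-diacetoxy-1,10-epoxygermacra-4,7(11)-dien-12,6-olide (target)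
Conditions: mCPBA (1.05 equiv), NaHCO3, CH2Cl2, −20 → 0 °C
Reagents that add atoms: 3-chloroperbenzoic acid, OOC(=O)c1cccc(Cl)c1
Why: Prilezhaev epoxidation; C1=C10 is the only electron-rich alkene, since C4=C5 carries an allylic acetate and the allylic lactone oxygen and C7=C11 is conjugated to the carbonyl. Stereospecific syn addition to the E alkene from the outer face of the crown conformer (C14 and C15 syn, ring sense fixed by C6) should give the (1R,10R) trans-epoxide; bicarbonate prevents acid-induced transannular cyclisation.

Compound list

1 | α-santonin (3-oxo-11βH-eudesma-1,4-dien-12,6α-olide) | C[C@H]1[C@@H]2CC[C@]3(C=CC(=O)C(=C3[C@H]2OC1=O)C)C | starting material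
2 | 3-oxo-4αH,5αH,11βH-eudesman-12,6α-olide (tetrahydrosantonin, axial 4β-methyl epimer) | C[C@H]1[C@@H]2CC[C@@]3(C)CCC(=O)[C@H](C)[C@@H]3[C@H]2OC1=O | intermediate (not isolated)
3 | 3-oxo-4βH,5αH,11βH-eudesman-12,6α-olide (tetrahydrosantonin, equatorial 4α-methyl) | C[C@H]1[C@@H]2CC[C@@]3(C)CCC(=O)[C@@H](C)[C@@H]3[C@H]2OC1=O | intermediate
4 | phenylselenenyl chloride | Cl[Se]c1ccccc1 | starting material
5 | 3-oxo-2α,11β-bis(phenylseleno)-4βH,5αH-eudesman-12,6α-olide | C[C@@]1([Se]c4ccccc4)[C@@H]2CC[C@@]3(C)C[C@@H]([Se]c4ccccc4)C(=O)[C@@H](C)[C@@H]3[C@H]2OC1=O | intermediate (not isolated)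
6 | 3-oxo-4βH,5αH-eudesma-1,11(13)-dien-12,6α-olide | C=C1[C@@H]2CC[C@@]3(C)C=CC(=O)[C@@H](C)[C@@H]3[C@H]2OC1=O | intermediate
7 | N-methylmorpholine N-oxide | C[N+]1([O-])CCOCC1 | starting material
8 | 11β,13-dihydroxy-3-oxo-4βH,5αH-eudesm-1-en-12,6α-olide | OC[C@@]1(O)[C@@H]2CC[C@@]3(C)C=CC(=O)[C@@H](C)[C@@H]3[C@H]2OC1=O | intermediate
9 | acetic anhydride | CC(=O)OC(C)=O | starting material
10 | isopropenyl acetate | CC(=C)OC(C)=O | starting material
11 | 13-acetoxy-11β-hydroxy-3-oxo-4βH,5αH-eudesm-1-en-12,6α-olide | CC(=O)OC[C@@]1(O)[C@@H]2CC[C@@]3(C)C=CC(=O)[C@@H](C)[C@@H]3[C@H]2OC1=O | intermediate (not isolated)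
12 | 3,11β,13-triacetoxy-5αH-eudesma-1,3-dien-12,6α-olide | CC(=O)OC[C@@]1(OC(C)=O)[C@@H]2CC[C@@]3(C)C=CC(OC(C)=O)=C(C)[C@@H]3[C@H]2OC1=O | intermediate
13 | 3,11β,13-triacetoxygermacra-1(10),2,4-trien-12,6α-olide (ring bonds trans, cis, trans) | CC(=O)OC[C@@]1(OC(C)=O)[C@@H]2CC/C(C)=C/C=C(OC(C)=O)\C(C)=C\[C@H]2OC1=O | intermediate
14 | 11β,13-diacetoxy-3-oxogermacra-1(10)E,4E-dien-12,6α-olide | CC(=O)OC[C@@]1(OC(C)=O)[C@@H]2CC/C(C)=C/CC(=O)/C(C)=C/[C@H]2OC1=O | intermediate (not isolated)
15 | 11β,13-diacetoxy-3β-hydroxygermacra-1(10)E,4E-dien-12,6α-olide | CC(=O)OC[C@@]1(OC(C)=O)[C@@H]2CC/C(C)=C/C[C@H](O)/C(C)=C/[C@H]2OC1=O | intermediate (not isolated)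
16 | 3β,11β,13-trihydroxygermacra-1(10)E,4E-dien-12,6α-olide | OC[C@@]1(O)[C@@H]2CC/C(C)=C/C[C@H](O)/C(C)=C/[C@H]2OC1=O | intermediate
17 | 3β,13-diacetoxy-11β-hydroxygermacra-1(10)E,4E-dien-12,6α-olide | CC(=O)OC[C@@]1(O)[C@@H]2CC/C(C)=C/C[C@H](OC(C)=O)/C(C)=C/[C@H]2OC1=O | intermediate
18 | 3β,13-diacetoxygermacra-1(10)E,4E,7(11)-trien-12,6α-olide | CC(=O)OCC1=C2CC/C(C)=C/C[C@H](OC(C)=O)/C(C)=C/[C@H]2OC1=O | intermediate
19 | 3-chloroperbenzoic acid | OOC(=O)c1cccc(Cl)c1 | starting material
20 | (1R,3S,4E,6R,10R)-3,13-diacetoxy-1,10-epoxygermacra-4,7(11)-dien-12,6-olide (CNP0294733.1) | CC(=O)OCC1=C2CC[C@@]3(C)O[C@@H]3C[C@H](OC(C)=O)/C(C)=C/[C@H]2OC1=O | target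

Total step count: 9. Longest linear sequence: 9 steps, from 1 to 20.

Least certain steps

Step 5 (key step). The opening is photoreversible, so conversion is limited and prolonged irradiation leads to secondary photoisomerisation. The triene can also reclose thermally by the disrotatory path to a cis-fused diene while it waits for the slower unmasking in step 6. Fallback: change the enol derivative so that unmasking is fast and unconverted diene is recyclable. Setting out from 11 (isolated after the first stage of step 4), Et3SiOSO2CF3/Et3N should give the bis(triethylsilyl) dienol ether F1. Irradiation as in step 5 gives the silyl trienol ether F2. Buffered HF·pyridine at −78 → 0 °C cleaves the silyl enol ether within minutes and then the tertiary silyl ether, turning the labile triene into the hydroxy dienone F3, while unconverted F1 returns 11. Luche reduction (NaBH4, CeCl3·7H2O, MeOH, −78 °C) gives the diol monoacetate F4, and Ac2O/pyridine brings the material back to the route at 17.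

Step 8. The elimination may lose regiocontrol (proton removal from C13 to give an enol acetate), the 13-acetate may participate, or chloride may substitute at C11. These are possible because the α-carbonyl position cannot carry positive charge and the transition state is therefore carbanion-like. Fallback: replace the 13-acetate by a non-participating, bulky ether before the elimination. Setting out from 16, tBuPh2SiCl/imidazole silylates the primary hydroxyl to give the 13-silyl ether F5; Ac2O/pyridine gives the 3-acetate F6; SOCl2/pyridine gives the silyloxymethyl butenolide F7; HF·pyridine gives the 13-alcohol F8; Ac2O/pyridine returns to the route at 18.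

Step 6. Hydride may add with poor facial selectivity to the transient dienone (giving the 3α-alcohol), conjugate reduction may compete, or C1=C10 may migrate into conjugation before reduction. The facial preference rests on a conformational argument for a mobile ring. Fallback: separate unmasking from reduction and put C3 under reagent control. Setting out from 13, cold methanolysis alone (K2CO3, MeOH, −40 °C, AcOH quench) gives dienone 14, now isolated. CBS reduction with (R)-2-methyl-CBS-oxazaborolidine and catecholborane (toluene, −78 °C; the alkenyl side acts as the large group) should give 15, and K2CO3/MeOH returns to the route at 16.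

Step 9. The peracid may attack the wrong face of C1=C10 if the planar butenolide changes the ring conformation, C4=C5 may be epoxidised in competition, or the product may cyclise transannularly under acid. Fallback: epoxidise before the dehydration, when C7 is still tetrahedral and the ring has the trans-lactone crown shape for which outer-face attack on C1=C10 is the established course. Setting out from 17, mCPBA/NaHCO3 gives the epoxy alcohol F9, and dehydration under neutral conditions with Martin sulfurane (Ph2S[OC(CF3)2Ph]2, CH2Cl2, 0 °C) leads directly to 20.

Step 2. The second deprotonation may be incomplete, or proton transfer from the more acidic α-seleno ketone may intervene, leaving the lactone unfunctionalised or putting two selenium atoms on C2. Fallback: address the two acidic sites one after the other. Setting out from 3, LiN(iPr)2/Me3SiCl at −78 °C gives the kinetic trimethylsilyl enol ether F10. A further equivalent of LiN(iPr)2 then forms only the lactone enolate, and PhSeCl (2.2 equiv) selenenylates both the lactone enolate and the silyl enol ether to give 5, which is oxidised as in step 2 to rejoin the route at 6.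

Further compounds

F1 | step 5 | 13-acetoxy-3,11β-bis(triethylsilyloxy)-5αH-eudesma-1,3-dien-12,6α-olide | CC(=O)OC[C@@]1(O[Si](CC)(CC)CC)[C@@H]2CC[C@@]3(C)C=CC(O[Si](CC)(CC)CC)=C(C)[C@@H]3[C@H]2OC1=O
F2 | step 5 | 13-acetoxy-3,11β-bis(triethylsilyloxy)germacra-1(10),2,4-trien-12,6α-olide | CC(=O)OC[C@@]1(O[Si](CC)(CC)CC)[C@@H]2CC/C(C)=C/C=C(O[Si](CC)(CC)CC)\C(C)=C\[C@H]2OC1=O
F3 | step 5 | 13-acetoxy-11β-hydroxy-3-oxogermacra-1(10)E,4E-dien-12,6α-olide | CC(=O)OC[C@@]1(O)[C@@H]2CC/C(C)=C/CC(=O)/C(C)=C/[C@H]2OC1=O
F4 | step 5 | 13-acetoxy-3β,11β-dihydroxygermacra-1(10)E,4E-dien-12,6α-olide | CC(=O)OC[C@@]1(O)[C@@H]2CC/C(C)=C/C[C@H](O)/C(C)=C/[C@H]2OC1=O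
F5 | step 8 | 13-(tert-butyldiphenylsilyloxy)-3β,11β-dihydroxygermacra-1(10)E,4E-dien-12,6α-olide | CC(C)(C)[Si](c1ccccc1)(c1ccccc1)OC[C@@]1(O)[C@@H]2CC/C(C)=C/C[C@H](O)/C(C)=C/[C@H]2OC1=O
F6 | step 8 | 3β-acetoxy-13-(tert-butyldiphenylsilyloxy)-11β-hydroxygermacra-1(10)E,4E-dien-12,6α-olide | CC(C)(C)[Si](c1ccccc1)(c1ccccc1)OC[C@@]1(O)[C@@H]2CC/C(C)=C/C[C@H](OC(C)=O)/C(C)=C/[C@H]2OC1=O
F7 | step 8 | 3β-acetoxy-13-(tert-butyldiphenylsilyloxy)germacra-1(10)E,4E,7(11)-trien-12,6α-olide | CC(C)(C)[Si](c1ccccc1)(c1ccccc1)OCC1=C2CC/C(C)=C/C[C@H](OC(C)=O)/C(C)=C/[C@H]2OC1=O
F8 | step 8 | 3β-acetoxy-13-hydroxygermacra-1(10)E,4E,7(11)-trien-12,6α-olide | OCC1=C2CC/C(C)=C/C[C@H](OC(C)=O)/C(C)=C/[C@H]2OC1=O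
F0 | step 6 | none | none
F9 | step 9 | (1R,10R)-3β,13-diacetoxy-1,10-epoxy-11β-hydroxygermacr-4E-en-12,6α-olide | CC(=O)OC[C@@]1(O)[C@@H]2CC[C@@]3(C)O[C@@H]3C[C@H](OC(C)=O)/C(C)=C/[C@H]2OC1=O
F10 | step 2 | 3-(trimethylsilyloxy)-4βH,5αH,11βH-eudesm-2-en-12,6α-olide | C[C@H]1[C@@H]2CC[C@@]3(C)CC=C(O[Si](C)(C)C)[C@@H](C)[C@@H]3[C@H]2OC1=O
A1 | alternative 1 | bis(tert-butyldimethylsilyl) ether of the deacetylated target (3,13-bis-silyloxy-1,10-epoxygermacra-4,7(11)-dien-12,6-olide) | CC(C)(C)[Si](C)(C)OCC1=C2CC[C@@]3(C)O[C@@H]3C[C@H](O[Si](C)(C)C(C)(C)C)/C(C)=C/[C@H]2OC1=O
A2 | alternative 1 | open-chain C1 diphenylsulfonium tetrafluoroborate with C10 methyl ketone (1,10-seco precursor of A1) | CC(C)(C)[Si](C)(C)OCC1=C(CCC(C)=O)[C@@H](/C=C(\C)[C@H](CC[S+](c2ccccc2)c2ccccc2)O[Si](C)(C)C(C)(C)C)OC1=O.F[B-](F)(F)F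
A3 | alternative 2 | ten-membered E,E-dienyl enol triflate (C3 PMB ether, C6 MOM ether, C7 dioxolane) | O=S(=O)(O/C1=C\C[C@H](OCc2ccc(OC)cc2)/C(C)=C/[C@@H](OCOC)C2(OCCO2)CC1)C(F)(F)F
A4 | alternative 2 | trans-1-vinyl-2-alkenylcyclohexanol with E enol ether (C6 MOM ether, C7 dioxolane) | C=C[C@]1(O)CCC2(OCCO2)[C@H](OCOC)[C@H]1/C(C)=C/OCc1ccc(OC)cc1
A5 | alternative 3 | ten-membered cycloalkyne bis(tert-butyldimethylsilyl) ether (C4≡C5) | CC(C)(C)[Si](C)(C)OCC1=C2CC[C@@]3(C)O[C@@H]3C[C@H](O[Si](C)(C)C(C)(C)C)C#C[C@H]2OC1=O
A6 | alternative 3 | open-chain bis(1-propynyl) precursor of A5 (methyl-capped alkynes at C4 and C5) | CC(C)(C)[Si](C)(C)OCC1=C(CC[C@@]2(C)O[C@@H]2C[C@H](O[Si](C)(C)C(C)(C)C)C#CC)[C@@H](C#CC)OC1=O
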